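1. The blue run's L readings cannot by themselves prove a delay: a straight line from zero through the last reading misses the reading at 6.00 h by 0.54 percentage points, against a scatter of 0.5 points. Between 6.00 h and 10.0 h it gains s = 0.00575 h⁻¹ of the J charged, and at that rate 10.0 h would give 5.75%, but it reads 4.4%. J sits in the first phase and D in the second, so a lag (induction period), as for a reagent that has to cross, is allowed by the blue run, though not forced.

the same everywhere: J 40 mM

| flask | D | remark | time | volume of the second phase over the first |
|---|---|---|---|---|
| grey | 1 equiv | run made earlier |  |  |
| blue | 1.5 equiv | run made earlier |  |  |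
| flask | 2.00 equiv |  | 15 h | 0.50 |

| run | time / h | L / % | J / % |
|---|---|---|---|
| grey | 0.667 | 0 | 100.4 |
| grey | 1.50 | 0.5 | 99.5 |
| grey | 4.00 | 0.2 | 99.2 |
| grey | 10.0 | 2.2 | 95.4 |
| blue | 1.00 | 0 | 100.4 |
| blue | 3.00 | 0.8 | 100.0 |
| blue | 6.00 | 2.1 | 96.5 |
| blue | 10.0 | 4.4 | 93.5 |

(readings scatter by 0.5 percentage points)

- the L standing at 15 h, as a percentage of the J charged
- the change that raises the amount of L at 15 h, in percent of the J charged most ("none" if none brings more than 2 percentage points) (spring / winter / none)
- amount of L at 15 h, in percent of the J charged, after winter

- spring: doubling the amount of D, all else as stated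
- winter: doubling the transfer coefficient of D, all else as stated

- in the second phase: D; everything else is in the first
- charges count per volume of the first phase; a concentration in a rate is the amount of a species over the volume of its own phase; every rate counts per litre of the first phase
- the earlier runs hold the two phases in the same ratio of volumes as the flask asked about

2. The late blue line, run back to zero L, gives a lag τ = 2.35 h, as a reading. The grey run's late slope is 0.00333 h⁻¹. From grey to blue, D rises by a factor 1.50 and the slope by 1.73, so slope proportional to D is a fair reading within the scatter. That gives this flask its feed slope f = 0.00767 h⁻¹, the L gained per hour after the lag.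

3. What to watch is J: at 10.0 h the blue run lacks 2.1 points of the J charged beyond what L holds, so something besides L may be taking J.

4. My own reckoning for this flask is f(t − τ) = 9.70% at 15 h, with no loss set against it. Spring doubles f and adds that same amount. Winter, if it halves τ, adds 0.9 points, so spring gains more, and winter stands near 10.6%.

5. The forecast says 10.5%, spring and 12% after winter. Its figure for L is higher than mine, its choice the same, on the ground that “Doubling D roughly doubles the rate”.

6. The flask gives 8.27%. Spring adds 7.7 points and winter 2.8 points, so the best change is spring, and winter stands at 11.1%. The forecast held on all three. Here Q is D once in the first phase, and G is the other product.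

    Q ⇌ D, rate k1*([Q] - [D]/K1) per volume of the first phase (partition coefficient = 20.0, kL = 3.80 × 10⁻⁵ s⁻¹)
    J + Q ⇌ L (K = 240 M⁻¹, k = 7.90 × 10⁻⁴ M⁻¹ s⁻¹)
    J + L → G (k = 4.50 × 10⁻⁴ M⁻¹ s⁻¹)

The line f(t − τ) gives 3.95% at 7.50 h, where the flask holds 3.97% of L. At 15.0 h the line gives 9.70%, the flask holds 8.27%, and G holds 6.95%. At that time J + Q → L, forward rate alone, uses J 2.2 times as fast as J + L → G, which spends L as it runs. The same flask read at 40 h holds 13.6%, and the line gives 28.9%, twice that.

The data come from a simulation with constants of no real substance, and the scatter is random.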